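## The problem

Target 13 is the 7-O-ether of 8-methoxycoumarin with an oxidised geranyl chain, 3',7'-dimethyloct-6'-enyl numbered from the ArO–CH2 carbon C1', in which C2'–C3' carry a trisubstituted oxirane, C5' a secondary allylic hydroxyl and C6'=C7' the terminal trisubstituted alkene. The coumarin is bought, so the oxirane is the only ring to close and the work is a ten-carbon chain with three stereocentres, (2'R,3'R,5'R). C3' is quaternary (O, CH3, C2', C4') and is the difficult centre; on the oxirane C1' and C4' are trans, and the C5'–O bond is 1,3-anti to the C3'–O bond in the extended chain. A stereocentre at C2' can therefore set C3' by 1,2-induction and an oxygen on C3' can set C5' by 1,3-induction, so one purchased stereocentre can in principle pay for all three. The sensitive groups are the coumarin lactone with its C3=C4 bond (hydroxide, hydride donors, organometallic reagents, hydrogenation), the ArO–CH2 bond whenever a carbonyl sits at C3' (β-elimination of the phenoxide), and the epoxide and the prenyl-type allylic alcohol (acid). The enabling feature is that C3' is a tertiary carbinol β to the C5' oxygen, an aldol retron C3'(OH)–C4'–C5'(=O), whose neighbour C2' can carry a chlorine that first steers the addition to the C3' carbonyl and then leaves in the oxirane closure.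

## Retrosynthesis

**13 ⇒ 12.** The C2'–O bond of the oxirane is cut, giving chloro diol 12 with a free tertiary C3' hydroxyl and an (S)-configured C2'–Cl. The other oxirane bond, C3'–O, would require SN2 at a quaternary carbon, and epoxidation of an alkene would require reagent control and a protected C5' hydroxyl. With this cut the acid-labile epoxide appears only in the last step. The forward reaction must be a backside displacement with inversion at C2' that outruns 5-exo attack by the C5' hydroxyl.

**12 ⇒ 11.** The C5' carbinol is traced to a ketone. No bond is cut, but the aldol retron is exposed and C5' becomes a problem of 1,3-induction from the C3' hydroxyl. The forward step must give the 1,3-anti diol from a tertiary carbinol and reduce an enone in the 1,2 sense without touching the lactone.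

**11 ⇒ 6 + 9.** The C3'–C4' bond is cut, the only cut that makes the quaternary centre in the bond-forming event. A cut at C4'–C5' would set C5' but leave C3' unsolved, and a cut at C2'–C3' would need an α-chloro carbanion equivalent. The chain falls into the C4 α-chloro methyl ketone 6, which carries the coumarin and one stereocentre, and the achiral C6 silyl dienol ether 9. The forward reaction must select one face of the ketone under control of C2' and must run without base, because 6 can epimerise and can lose its aryloxide.

**9 ⇒ 7.** The dienol ether is the kinetic O-silyl derivative of mesityl oxide 7. One step from a bulk chemical supplies C4'–C8' and the 7'-methyl.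

**6 ⇒ 5 ⇒ 3 + 4.** The ketone is taken back to secondary alcohol 5, so that C2'–Cl sits next to a carbonyl only in the step before the aldol. The C1'–O ether bond is then cut to phenol 4 and chloro diol 3. An entry that builds the methyl ketone by acylating a methylmetal reagent was set aside: it would keep C2'–Cl beside an activated carboxyl derivative for several steps and bring an organometallic reagent to the coumarin. The forward etherification must distinguish the primary from the secondary hydroxyl of 3.

**3 ⇒ 2 ⇒ 1.** Diol 3 is the reduction product of chloro acid 2, which comes from D-threonine 1 by replacement of NH2 by Cl with retention. The amino acid supplies C1' (its carboxyl carbon), C2', C3' and the 3'-methyl; its C3 hydroxyl is the latent ketone. The D series is required because the carboxyl carbon becomes C1', which reverses the sense of the descriptor at C2'.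

## Roads not taken

**Alternative 1:** The cut removes the 3'-methyl and the C1'–C2' bond. Forward, terminal alkyne A1 takes up methyl and aluminium in syn fashion from Al(CH3)3 with catalytic Cp2ZrCl2, and the alkenyl metal is trapped with formaldehyde A2 to give E-allylic alcohol A3. Asymmetric epoxidation of the allylic alcohol, Mitsunobu etherification with 4 and desilylation would finish 13.
- Merits: complete E control, and an epoxidation of a geraniol-type allylic alcohol under reagent control, which is among the most dependable asymmetric reactions known.
- Weak points: C5' must be bought with a separate enantioselective propargylation before the key step. A silyl group has to be carried and removed. The allylic silyl ether must survive a strongly Lewis acidic aluminium reagent.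
- Comparison: this road is no longer than the chosen one, and its control of C2' and C3' is more certain. The chosen plan sets against it that it needs no protecting group and no chiral reagent, that all three centres derive from one amino acid, and that the epoxide is made last and is not carried through etherification and fluoride treatment.

**Alternative 2:** The cut is C4'–C5'. Silyl dienolate A4 attacks enal A5 through its γ-carbon under SiCl4 and a chiral bisphosphoramide to give hydroxy dienoate A6. Silylation and ester reduction lead to A3, where this road joins alternative 1.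
- Merits: two five-carbon units are joined in one catalytic asymmetric step that sets C5' and the E alkene together. The route is the most convergent of all and about as short as the chosen plan.
- Weak points: γ-regioselectivity and enantioselectivity must hold for a β,β-disubstituted enal. The ester must be reduced. Three further steps (epoxidation, etherification, desilylation) each act on an increasingly acid-sensitive allylic or epoxy alcohol.
- Comparison: in convergence and precedent this road is at least equal to the chosen plan. The chosen plan offers freedom from protecting groups and from two different chiral catalyst systems, and relays one stereocentre into the other two instead of setting three independently.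

**Alternative 3:** The cut is C2'–C3'. Aldehyde A7 reacts with E-configured γ-silyloxy allylboronate A8 under a chiral phosphoric acid through a chair transition state to give A9, with C2' and C3' set together and the coumarin already in place.
- Merits: both epoxide carbons are fixed in one catalyst-controlled step, and no α-chloro ketone has to be handled.
- Weak points: the product ends in a vinyl group. C4'–C8' still have to be added by hydroboration, oxidation and alkenyl addition, with C5' set by weak 1,3-induction or a further catalyst. The geometrically pure tetrasubstituted boronate is hard to obtain, the α-aryloxy aldehyde is enolisable, and epoxide closure needs activation of the C2' hydroxyl and unmasking of a tertiary silyl ether.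
- Comparison: this road is clearly longer. Its one advantage is catalyst control at the quaternary centre. The chosen plan answers with a C3'–C4' bond formation that delivers the full carbon skeleton at once.

Key step: step 6

Assumption: D-threonine (1), 7-hydroxy-8-methoxycoumarin (4) and mesityl oxide (7) are taken as purchased; the side chain is numbered from the ArO–CH2 carbon as C1'.

## Route

Step 1
Reactants: 1 D-threonine
Product: 2 (2R,3S)-2-chloro-3-hydroxybutanoic acid
Conditions: NaNO2, 6 M HCl, 0 °C → rt
Reagents that add atoms: hydrogen chloride (aqueous), SMILES Cl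
Why: Diazotisation of an α-amino acid in hydrochloric acid, the classical route to 2-chloro acids; the carboxylate displaces N2 and chloride opens the transient acyloxy bridge, two inversions that return the original spatial arrangement at C2, and the C3 carbinol is not involved.

Step 2
Reactants: 2 (2R,3S)-2-chloro-3-hydroxybutanoic acid
Product: 3 (2S,3S)-2-chlorobutane-1,3-diol
Conditions: BH3·SMe2, THF, 0 °C → rt; MeOH quench, evaporation
Reagents that add atoms: none
Why: Chemoselective borane reduction of a carboxylic acid leaves the C–Cl bond and both stereocentres untouched, and methanolysis removes boron as volatile trimethyl borate; the descriptor at C2 changes from R to S only because CH2OH ranks below C3.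

Step 3
Reactants: 3 (2S,3S)-2-chlorobutane-1,3-diol; 4 7-hydroxy-8-methoxy-2H-chromen-2-one
Product: 5 7-{[(2S,3S)-2-chloro-3-hydroxybutyl]oxy}-8-methoxy-2H-chromen-2-one
Conditions: PPh3, DIAD, THF, 0 °C → rt (slight excess of 3)
Reagents that add atoms: none
Why: Mitsunobu etherification; the acidic 7-hydroxycoumarin is a good pronucleophile and the primary oxyphosphonium is displaced much faster than the secondary one, as in the etherification of butane-1,3-diol and of 2-haloethanols, so neither stereocentre is touched and the neutral medium spares chlorohydrin and lactone.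

Step 4
Reactants: 5 7-{[(2S,3S)-2-chloro-3-hydroxybutyl]oxy}-8-methoxy-2H-chromen-2-one
Product: 6 7-[(2S)-2-chloro-3-oxobutoxy]-8-methoxy-2H-chromen-2-one
Conditions: Dess–Martin periodinane, CH2Cl2, 0 °C → rt; dilution with Et2O, filtration through a short silica pad, used at once
Reagents that add atoms: none
Why: Dess–Martin oxidation of a chlorohydrin is a standard, essentially neutral route to α-chloro ketones; with no enolising base present and only acetic acid released, the C2' configuration and the β-aryloxy group should persist.

Step 5
Reactants: 7 mesityl oxide (4-methylpent-3-en-2-one)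
Product: 9 4-methyl-2-(trimethylsilyloxy)penta-1,3-diene, via lithium dienolate 8 (not isolated)
Conditions: LiN(iPr)2, THF, −78 °C; then TMSCl, −78 °C → rt; distillation
Reagents that add atoms: chlorotrimethylsilane, SMILES C[Si](C)(C)Cl
Why: Kinetic deprotonation of the enone at the α'-methyl group by the hindered lithium amide, then O-silylation of the cross-conjugated dienolate, gives the 2-silyloxydiene; no stereocentre is formed.

Step 6
Reactants: 6 7-[(2S)-2-chloro-3-oxobutoxy]-8-methoxy-2H-chromen-2-one; 9 4-methyl-2-(trimethylsilyloxy)penta-1,3-diene
Product: 11 7-{[(2S,3R)-2-chloro-3-hydroxy-3,7-dimethyl-5-oxooct-6-en-1-yl]oxy}-8-methoxy-2H-chromen-2-one, via difluoroboryl aldolate 10 (not isolated)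
Conditions: BF3·OEt2 (2 equiv), CH2Cl2, −78 °C; then aq. NaHCO3
Reagents that add atoms: none
Why: BF3 binds the C3' carbonyl oxygen, and the terminal CH2 of 9, its only nucleophilic enol-ether carbon, attacks C3' through an open transition state; loss of silicon as fluorotrimethylsilane leaves boron aldolate 10, which the work-up hydrolyses to 11 (Mukaiyama aldol addition). The closest known reactions are Lewis-acid-mediated enol silane additions to α-chloro aldehydes, which give 1,2-anti chlorohydrins, and Cornforth-type additions of organometallic reagents to α-chloro ketones. One bond, C3'–C4', is formed and no ring closes. The new centre C3' is controlled by C2': with C–Cl opposed to the C=O dipole (Cornforth), or perpendicular to the carbonyl plane and anti to the nucleophile (polar Felkin–Anh), the enol ether passes the C2' hydrogen and not the aryloxymethyl arm, and both arrangements lead to 3'R. BF3 has a single free coordination site, so a carbonyl–chlorine chelate, which would expose the other face, cannot form. The step needs this face selectivity, chemoselectivity for the chlorine-activated ketone over the unreactive lactone carbonyl, and the absence of base, so that epimerisation at C2', β-loss of the aryloxide and retro-aldol cleavage of the tertiary adduct cannot start.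

Step 7
Reactants: 11 7-{[(2S,3R)-2-chloro-3-hydroxy-3,7-dimethyl-5-oxooct-6-en-1-yl]oxy}-8-methoxy-2H-chromen-2-one
Product: 12 7-{[(2S,3R,5R)-2-chloro-3,5-dihydroxy-3,7-dimethyloct-6-en-1-yl]oxy}-8-methoxy-2H-chromen-2-one
Conditions: Me4NBH(OAc)3, MeCN/AcOH, −40 → −20 °C; then aq. potassium sodium tartrate
Reagents that add atoms: none
Why: Evans–Saksena hydroxyl-directed reduction; the C3' hydroxyl exchanges with an acetate on boron and hydride is delivered internally through a chair in which the larger C2' branch is equatorial and the methyl axial, giving the 1,3-anti diol, which is 5'R; the reagent leaves lactone and alkenes alone and the acidic medium excludes retro-aldol cleavage.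

Step 8
Reactants: 12 7-{[(2S,3R,5R)-2-chloro-3,5-dihydroxy-3,7-dimethyloct-6-en-1-yl]oxy}-8-methoxy-2H-chromen-2-one
Product: 13 7-{[(2R,3R)-3-[(2R)-2-hydroxy-4-methylpent-3-en-1-yl]-3-methyloxiran-2-yl]methoxy}-8-methoxy-2H-chromen-2-one
Conditions: K2CO3, MeOH, 0 °C → rt
Reagents that add atoms: none
Why: Intramolecular Williamson displacement (3-exo-tet); the C3' alkoxide attacks C2' anti to chloride, inverting it from S to R and placing C1' and C4' trans on the oxirane; closure from the vicinal alkoxide should outrun 5-exo attack by the C5' hydroxyl at this temperature, and 7-alkoxycoumarins tolerate carbonate in methanol.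

## Compound list

1 | D-threonine, (2R,3S)-2-amino-3-hydroxybutanoic acid | C[C@H](O)[C@@H](N)C(=O)O | starting material
2 | (2R,3S)-2-chloro-3-hydroxybutanoic acid | C[C@H](O)[C@@H](Cl)C(=O)O | intermediate
3 | (2S,3S)-2-chlorobutane-1,3-diol | C[C@H](O)[C@@H](Cl)CO | intermediate
4 | 7-hydroxy-8-methoxy-2H-chromen-2-one | COc1c(O)ccc2ccc(=O)oc12 | starting material
5 | 7-{[(2S,3S)-2-chloro-3-hydroxybutyl]oxy}-8-methoxy-2H-chromen-2-one | COc1c(OC[C@H](Cl)[C@H](C)O)ccc2ccc(=O)oc12 | intermediate
6 | 7-[(2S)-2-chloro-3-oxobutoxy]-8-methoxy-2H-chromen-2-one | COc1c(OC[C@H](Cl)C(C)=O)ccc2ccc(=O)oc12 | intermediate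
7 | mesityl oxide, 4-methylpent-3-en-2-one | CC(C)=CC(C)=O | starting material
8 | lithium 4-methylpenta-1,3-dien-2-olate | [Li+].[O-]C(=C)C=C(C)C | intermediate
9 | 4-methyl-2-(trimethylsilyloxy)penta-1,3-diene | CC(C)=CC(=C)O[Si](C)(C)C | intermediate
10 | 7-{[(2S,3R)-2-chloro-3-(difluoroboranyloxy)-3,7-dimethyl-5-oxooct-6-en-1-yl]oxy}-8-methoxy-2H-chromen-2-one | COc1c(OC[C@H](Cl)[C@](C)(OB(F)F)CC(=O)C=C(C)C)ccc2ccc(=O)oc12 | intermediate
11 | 7-{[(2S,3R)-2-chloro-3-hydroxy-3,7-dimethyl-5-oxooct-6-en-1-yl]oxy}-8-methoxy-2H-chromen-2-one | COc1c(OC[C@H](Cl)[C@](C)(O)CC(=O)C=C(C)C)ccc2ccc(=O)oc12 | intermediate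
12 | 7-{[(2S,3R,5R)-2-chloro-3,5-dihydroxy-3,7-dimethyloct-6-en-1-yl]oxy}-8-methoxy-2H-chromen-2-one | COc1c(OC[C@H](Cl)[C@](C)(O)C[C@@H](O)C=C(C)C)ccc2ccc(=O)oc12 | intermediate
13 | 7-{[(2R,3R)-3-[(2R)-2-hydroxy-4-methylpent-3-en-1-yl]-3-methyloxiran-2-yl]methoxy}-8-methoxy-2H-chromen-2-one | COc1c(OC[C@H]2O[C@]2(C)C[C@@H](O)C=C(C)C)ccc2ccc(=O)oc12 | target

## Step count and risks

Total steps: 8. Longest linear sequence: 7 (steps 1–4 and 6–8 from 1); step 5 is a one-step side branch.

**Step 6 (key step).** Three things may go wrong.
- Face selectivity may be poor, because in a methyl ketone the dipole-opposed conformer places chlorine against the methyl group and the energy gap between the competing transition states may shrink.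
- Conversion may be slow, since a ketone is a weaker electrophile than the aldehydes on which this induction is established.
- The Lewis acid may trigger epimerisation at C2' or loss of the aryloxide from 6.

Fallback, from 6 back to 11: a more nucleophilic and bulkier acetate equivalent is used, and the enone is completed afterwards. S-Ethyl thioacetate is converted with LiN(iPr)2 and TMSCl into 1-(ethylsulfanyl)-1-(trimethylsilyloxy)ethene F1. F1 is added to 6 under BF3·OEt2 at −78 °C to give S-ethyl (3R,4S)-4-chloro-3-hydroxy-5-[(8-methoxy-2-oxo-2H-chromen-7-yl)oxy]-3-methylpentanethioate F2. Liebeskind–Srogl coupling of F2 with purchased 2-methylprop-1-enylboronic acid (Pd2(dba)3, tri(2-furyl)phosphine, copper thiophene-2-carboxylate Cu(O2CC4H3S), THF, 50 °C) then gives 11 under neutral conditions.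

**Step 3.** The risk is incomplete discrimination between the two hydroxyls, giving etherification at the secondary carbinol, double etherification or a cyclic phosphorane that stalls the reaction. Fallback, from 3 back to 5: the primary hydroxyl is sulfonylated selectively (TsCl, pyridine, 0 °C) to give (2S,3S)-2-chloro-3-hydroxybutyl 4-methylbenzenesulfonate F3. F3 is displaced in DMF at 40 °C with the preformed, dried caesium salt of 4 (from 4 and CsOH·H2O), so that no base stronger than the phenoxide is present to close the chlorohydrin.

**Step 7.** The risk is erosion of 1,3-anti selectivity, because the tertiary carbinol must place one carbon substituent axial in the delivery chair and methyl and the C2' branch may not differ enough; the new allylic alcohol may also ionise in acetic acid. Fallback, from 11 back to 12: stereocontrol is moved from the substrate to a catalyst.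
- The C3' hydroxyl is capped with 1-(trimethylsilyl)imidazole in CH2Cl2 to give 7-{[(2S,3R)-2-chloro-3,7-dimethyl-5-oxo-3-(trimethylsilyloxy)oct-6-en-1-yl]oxy}-8-methoxy-2H-chromen-2-one F4.
- The enone is reduced by the Corey–Bakshi–Shibata method ((S)-2-methyl-CBS-oxazaborolidine, catecholborane, toluene, −78 °C; alkenyl as the large group, expected to give 5'R) to 7-{[(2S,3R,5R)-2-chloro-5-hydroxy-3,7-dimethyl-3-(trimethylsilyloxy)oct-6-en-1-yl]oxy}-8-methoxy-2H-chromen-2-one F5.
- The silyl ether is removed with citric acid in MeOH to give 12.

**Step 8.** The risk is competing displacement of chloride by the C5' hydroxyl (5-exo closure to a tetrahydrofuran) or methanolysis of the lactone while the chlorohydrin closes slowly. Fallback, from 12 back to 13: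
- The secondary C5' hydroxyl is silylated selectively (TBSCl, imidazole, DMF) to give 7-{[(2S,3R,5R)-5-(tert-butyldimethylsilyloxy)-2-chloro-3-hydroxy-3,7-dimethyloct-6-en-1-yl]oxy}-8-methoxy-2H-chromen-2-one F6.
- The oxirane is closed with NaH in THF at 0 °C to give 7-{[(2R,3R)-3-[(2R)-2-(tert-butyldimethylsilyloxy)-4-methylpent-3-en-1-yl]-3-methyloxiran-2-yl]methoxy}-8-methoxy-2H-chromen-2-one F7.
- The silyl group is removed with Bu4NF buffered with AcOH in THF to give 13.

## Further compounds

F1 | step 6 | 1-(ethylsulfanyl)-1-(trimethylsilyloxy)ethene | C=C(O[Si](C)(C)C)SCC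
F2 | step 6 | S-ethyl (3R,4S)-4-chloro-3-hydroxy-5-[(8-methoxy-2-oxo-2H-chromen-7-yl)oxy]-3-methylpentanethioate | COc1c(OC[C@H](Cl)[C@](C)(O)CC(=O)SCC)ccc2ccc(=O)oc12
F3 | step 3 | (2S,3S)-2-chloro-3-hydroxybutyl 4-methylbenzenesulfonate | C[C@H](O)[C@@H](Cl)COS(=O)(=O)c1ccc(C)cc1
F4 | step 7 | 7-{[(2S,3R)-2-chloro-3,7-dimethyl-5-oxo-3-(trimethylsilyloxy)oct-6-en-1-yl]oxy}-8-methoxy-2H-chromen-2-one | COc1c(OC[C@H](Cl)[C@](C)(O[Si](C)(C)C)CC(=O)C=C(C)C)ccc2ccc(=O)oc12
F5 | step 7 | 7-{[(2S,3R,5R)-2-chloro-5-hydroxy-3,7-dimethyl-3-(trimethylsilyloxy)oct-6-en-1-yl]oxy}-8-methoxy-2H-chromen-2-one | COc1c(OC[C@H](Cl)[C@](C)(O[Si](C)(C)C)C[C@@H](O)C=C(C)C)ccc2ccc(=O)oc12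
F6 | step 8 | 7-{[(2S,3R,5R)-5-(tert-butyldimethylsilyloxy)-2-chloro-3-hydroxy-3,7-dimethyloct-6-en-1-yl]oxy}-8-methoxy-2H-chromen-2-one | COc1c(OC[C@H](Cl)[C@](C)(O)C[C@@H](O[Si](C)(C)C(C)(C)C)C=C(C)C)ccc2ccc(=O)oc12
F7 | step 8 | 7-{[(2R,3R)-3-[(2R)-2-(tert-butyldimethylsilyloxy)-4-methylpent-3-en-1-yl]-3-methyloxiran-2-yl]methoxy}-8-methoxy-2H-chromen-2-one | COc1c(OC[C@H]2O[C@]2(C)C[C@@H](O[Si](C)(C)C(C)(C)C)C=C(C)C)ccc2ccc(=O)oc12
A1 | alternative 1 | tert-butyl(dimethyl){[(4R)-6-methylhept-5-en-1-yn-4-yl]oxy}silane | C#CC[C@@H](O[Si](C)(C)C(C)(C)C)C=C(C)C
A2 | alternative 1 | formaldehyde | C=O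
A3 | alternative 1 | (2E,5R)-5-(tert-butyldimethylsilyloxy)-3,7-dimethylocta-2,6-dien-1-ol | OC/C=C(\C)C[C@@H](O[Si](C)(C)C(C)(C)C)C=C(C)C
A4 | alternative 2 | tert-butyl[(1-methoxy-3-methylbuta-1,3-dien-1-yl)oxy]dimethylsilane | C=C(C)C=C(OC)O[Si](C)(C)C(C)(C)C
A5 | alternative 2 | 3-methylbut-2-enal | CC(C)=CC=O
A6 | alternative 2 | methyl (2E,5R)-5-hydroxy-3,7-dimethylocta-2,6-dienoate | COC(=O)/C=C(\C)C[C@@H](O)C=C(C)C
A7 | alternative 3 | [(8-methoxy-2-oxo-2H-chromen-7-yl)oxy]acetaldehyde | COc1c(OCC=O)ccc2ccc(=O)oc12
A8 | alternative 3 | tert-butyldimethyl{[(2E)-4-(4,4,5,5-tetramethyl-1,3,2-dioxaborolan-2-yl)but-2-en-2-yl]oxy}silane | C/C(O[Si](C)(C)C(C)(C)C)=C\CB1OC(C)(C)C(C)(C)O1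
A9 | alternative 3 | 7-{[(2S,3R)-3-(tert-butyldimethylsilyloxy)-2-hydroxy-3-methylpent-4-en-1-yl]oxy}-8-methoxy-2H-chromen-2-one | COc1c(OC[C@H](O)[C@](C)(O[Si](C)(C)C(C)(C)C)C=C)ccc2ccc(=O)oc12
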